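**Strategy.** Everything rests on cutting the exocyclic C(sp2)–C(sp3) bond between C1 of the trimethylcyclohexene ring (ring A) and the primary carbon C9 of the side chain. The feature exploited is that ring C1 is the carbonyl carbon of 2,2,6-trimethylcyclohexanone: the neighbouring C6 is quaternary, so the only enol triflate has the tetrasubstituted C1=C2 alkene of the target. The key step is a late Negishi coupling that joins this nine-carbon triflate to a sixteen-carbon alkylzinc iodide already carrying both stereocentres (C7, butenolide C5), the 2Z,5E skipped diene and the butenolide, under base-free conditions. Its precursor is a silyl-protected primary iodide assembled by cross-metathesis of two enantiopure fragments.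

Key step: step 14

Assumption: (2E)-3-methylpent-2-en-4-yn-1-ol, methyl (2S)-oxirane-2-carboxylate and (tributylstannyl)methanol are taken as commercial; the first is a small, water-soluble, volatile compound, so its early products are isolated by non-aqueous or continuous-extraction work-up.

**Step 1**
Reactants: 1 2,2,6-trimethylcyclohexanone
Product: 3 2,6,6-trimethylcyclohex-1-en-1-yl trifluoromethanesulfonate, via lithium enolate 2 (not isolated)
Conditions: LiN(iPr)2, THF, −78 to 0 °C; then PhNTf2, 0 °C to rt
Reagents that add atoms: N-phenylbis(trifluoromethanesulfonimide), O=S(=O)(N(c1ccccc1)S(=O)(=O)C(F)(F)F)C(F)(F)F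
Why: The ketone has an α-hydrogen on one side only, so deprotonation should give a single tetrasubstituted lithium enolate, which is O-sulfonylated (enol triflate formation).

**Step 2**
Reactants: 4 (2E)-3-methylpent-2-en-4-yn-1-ol
Product: 5 [(2R,3R)-3-ethynyl-3-methyloxiran-2-yl]methanol
Conditions: Ti(OiPr)4 (10 mol%), D-(−)-diisopropyl tartrate (12 mol%), t-BuOOH, 4 Å MS, CH2Cl2, −20 °C
Reagents that add atoms: tert-butyl hydroperoxide, CC(C)(C)OO
Why: Sharpless asymmetric epoxidation of a trisubstituted E allylic alcohol; the D-(−)-tartrate should direct oxygen to the face that gives the 2R,3R epoxide (mirror image of the geraniol/L-(+)-tartrate case), which sets the future C7 stereocentre under reagent control while the alkyne stays inert.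

**Step 3**
Reactants: 5 [(2R,3R)-3-ethynyl-3-methyloxiran-2-yl]methanol
Product: 7 (3S)-3-methylpent-4-ene-1,3-diol, via cyclic alkynyl diol aluminate 6 (not isolated)
Conditions: NaAlH2(OCH2CH2OMe)2 (Red-Al, 3.5 equiv), THF, 0 °C to rt; aq. potassium sodium tartrate work-up
Reagents that add atoms: none
Why: Red-Al bound to the primary alkoxide should deliver hydride intramolecularly to C2 (C3 is fully substituted), and the tertiary propargylic alkoxide so formed should direct trans-hydroalumination of the alkyne to the vinyl group (epoxy-alcohol opening to a 1,3-diol, then propargylic alcohol reduction); the C3–O bond is never broken, so C3 keeps its arrangement and is named S only because the priorities change.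

**Step 4**
Reactants: 7 (3S)-3-methylpent-4-ene-1,3-diol
Product: 8 (3S)-5-iodo-3-methylpent-1-en-3-ol
Conditions: I2, PPh3, imidazole, CH2Cl2, 0 °C
Reagents that add atoms: iodine, [I][I]
Why: Appel-type iodination should take the primary hydroxyl only, since the hindered tertiary allylic hydroxyl does not form an alkoxyphosphonium ion under these mild conditions.

**Step 5**
Reactants: 9 prop-2-yn-1-ol; 10 allylmagnesium bromide
Product: 12 (2Z)-3-iodo-2-(prop-2-en-1-yl)prop-2-en-1-ol, via chelated alkenylmagnesium alkoxide 11 (not isolated)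
Conditions: CH2=CHCH2MgBr (2.5 equiv), CuI (10 mol%), Et2O, 0 °C to rt; then I2, THF, −30 to 0 °C
Reagents that add atoms: iodine, [I][I]
Why: Hydroxyl-directed anti carbomagnesiation of a propargylic alcohol (Duboudin type): allyl is delivered to C2 and magnesium ends on C3 cis to the CH2O group in a five-membered chelate, and iodinolysis with retention should give the Z vinyl iodide, which fixes the geometry of the later trisubstituted alkene.

**Step 6**
Reactants: 12 (2Z)-3-iodo-2-(prop-2-en-1-yl)prop-2-en-1-ol
Product: 13 tert-butyl{[(2Z)-3-iodo-2-(prop-2-en-1-yl)prop-2-en-1-yl]oxy}dimethylsilane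
Conditions: TBSCl, imidazole, DMF, rt
Reagents that add atoms: tert-butyldimethylsilyl chloride, CC(C)(C)[Si](C)(C)Cl
Why: Standard silylation of a primary allylic alcohol, giving an ether that should survive the organometallic, basic and palladium steps that follow.

**Step 7**
Reactants: 13 tert-butyl{[(2Z)-3-iodo-2-(prop-2-en-1-yl)prop-2-en-1-yl]oxy}dimethylsilane; 14 methyl (2S)-oxirane-2-carboxylate
Product: 16 methyl (2S,4Z)-5-({[tert-butyl(dimethyl)silyl]oxy}methyl)-2-hydroxyocta-4,7-dienoate, via alkenylmagnesium chloride 15 (not isolated)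
Conditions: iPrMgCl·LiCl, THF, −20 °C; then CuI (10 mol%), 14, −40 to −20 °C
Reagents that add atoms: none
Why: Iodine–magnesium exchange with retention of alkene geometry, then CuI-catalysed SN2 opening of the glycidic ester at its unsubstituted C3, which at low temperature should outrun addition to the ester; the C2 stereocentre of 14 is not involved and becomes the S carbinol that will be butenolide C5.

**Step 8**
Reactants: 16 methyl (2S,4Z)-5-({[tert-butyl(dimethyl)silyl]oxy}methyl)-2-hydroxyocta-4,7-dienoate
Product: 17 methyl (2S,4Z)-2-acetoxy-5-({[tert-butyl(dimethyl)silyl]oxy}methyl)octa-4,7-dienoate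
Conditions: Ac2O, pyridine, DMAP (cat.), CH2Cl2, 0 °C to rt
Reagents that add atoms: acetic anhydride, CC(=O)OC(C)=O
Why: Routine O-acetylation of a secondary alcohol, which installs the two carbons that become C2 and C3 of the butenolide.

**Step 9**
Reactants: 17 methyl (2S,4Z)-2-acetoxy-5-({[tert-butyl(dimethyl)silyl]oxy}methyl)octa-4,7-dienoate
Product: 18 (5S)-5-[(2Z)-3-({[tert-butyl(dimethyl)silyl]oxy}methyl)hexa-2,5-dien-1-yl]-4-hydroxyfuran-2(5H)-one
Conditions: LiN(SiMe3)2 (2.2 equiv), THF, −78 °C; then 1 M HCl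
Reagents that add atoms: none
Why: Intramolecular Claisen (Dieckmann) condensation: the acetate enolate formed kinetically at the methyl group attacks the neighbouring methyl ester, methoxide leaves, and the second equivalent of base traps the product as the lithium tetronate, which should shield C5–H; C5 is not a reacting centre.

**Step 10**
Reactants: 18 (5S)-5-[(2Z)-3-({[tert-butyl(dimethyl)silyl]oxy}methyl)hexa-2,5-dien-1-yl]-4-hydroxyfuran-2(5H)-one
Product: 19 (2S)-2-[(2Z)-3-({[tert-butyl(dimethyl)silyl]oxy}methyl)hexa-2,5-dien-1-yl]-5-oxo-2,5-dihydrofuran-3-yl trifluoromethanesulfonate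
Conditions: Tf2O, iPr2NEt, CH2Cl2, −78 °C
Reagents that add atoms: trifluoromethanesulfonic anhydride, O=S(=O)(OS(=O)(=O)C(F)(F)F)C(F)(F)F
Why: O-sulfonylation of the vinylogous acid at low temperature should give the vinylogous acyl triflate, an excellent partner for palladium.

**Step 11**
Reactants: 19 (2S)-2-[(2Z)-3-({[tert-butyl(dimethyl)silyl]oxy}methyl)hexa-2,5-dien-1-yl]-5-oxo-2,5-dihydrofuran-3-yl trifluoromethanesulfonate
Product: 20 (5S)-5-[(2Z)-3-({[tert-butyl(dimethyl)silyl]oxy}methyl)hexa-2,5-dien-1-yl]-4-(hydroxymethyl)furan-2(5H)-one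
Conditions: Bu3SnCH2OH, Pd(PPh3)4 (5 mol%), LiCl, 1,4-dioxane, 80 °C
Reagents that add atoms: (tributylstannyl)methanol, CCCC[Sn](CCCC)(CCCC)CO
Why: Stille (Kosugi–Migita) hydroxymethylation: zerovalent palladium adds into the C–OTf bond, the CH2OH group is transferred from tin in preference to butyl, and reductive elimination should give the 4-(hydroxymethyl)butenolide under neutral conditions that leave C5 and the 1,4-diene alone.

**Step 12**
Reactants: 20 (5S)-5-[(2Z)-3-({[tert-butyl(dimethyl)silyl]oxy}methyl)hexa-2,5-dien-1-yl]-4-(hydroxymethyl)furan-2(5H)-one; 8 (3S)-5-iodo-3-methylpent-1-en-3-ol (3 equiv)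
Product: 21 (5S)-5-[(2Z,5E,7S)-3-({[tert-butyl(dimethyl)silyl]oxy}methyl)-7-hydroxy-9-iodo-7-methylnona-2,5-dien-1-yl]-4-(hydroxymethyl)furan-2(5H)-one
Conditions: second-generation Hoveyda–Grubbs catalyst [RuCl2(H2IMes)(=CH-C6H4-2-OiPr)] (5 mol%), CH2Cl2, 40 °C
Reagents that add atoms: none
Why: Olefin cross-metathesis between the unhindered allyl terminus of 20 and the vinyl group of 8, whose quaternary allylic carbon suppresses homodimerisation so that an excess can be used; the trisubstituted chain alkene and the butenolide alkene should not react, and the new disubstituted alkene should form as the E isomer under thermodynamic control.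

**Step 13**
Reactants: 21 (5S)-5-[(2Z,5E,7S)-3-({[tert-butyl(dimethyl)silyl]oxy}methyl)-7-hydroxy-9-iodo-7-methylnona-2,5-dien-1-yl]-4-(hydroxymethyl)furan-2(5H)-one
Product: 22 (5S)-5-[(2Z,5E,7S)-3-({[tert-butyl(dimethyl)silyl]oxy}methyl)-9-iodo-7-methyl-7-[(triethylsilyl)oxy]nona-2,5-dien-1-yl]-4-{[(triethylsilyl)oxy]methyl}furan-2(5H)-one
Conditions: TESOTf (2.5 equiv), 2,6-lutidine, CH2Cl2, −78 °C
Reagents that add atoms: triethylsilyl trifluoromethanesulfonate, CC[Si](CC)(CC)OS(=O)(=O)C(F)(F)F
Why: A silyl triflate with a hindered pyridine base should silylate both the primary and the tertiary hydroxyl at low temperature, where enolisation of the butenolide to a silyloxyfuran should not compete, and this removes every acidic proton before the organozinc is made.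

**Step 14**
Reactants: 22 (5S)-5-[(2Z,5E,7S)-3-({[tert-butyl(dimethyl)silyl]oxy}methyl)-9-iodo-7-methyl-7-[(triethylsilyl)oxy]nona-2,5-dien-1-yl]-4-{[(triethylsilyl)oxy]methyl}furan-2(5H)-one; 3 2,6,6-trimethylcyclohex-1-en-1-yl trifluoromethanesulfonate
Product: 24 (5S)-5-[(2Z,5E,7S)-3-({[tert-butyl(dimethyl)silyl]oxy}methyl)-7-methyl-7-[(triethylsilyl)oxy]-9-(2,6,6-trimethylcyclohex-1-en-1-yl)nona-2,5-dien-1-yl]-4-{[(triethylsilyl)oxy]methyl}furan-2(5H)-one, via alkylzinc iodide 23 (not isolated)
Conditions: Zn dust (activated with BrCH2CH2Br and Me3SiCl), LiCl, THF, 40 °C; then 3, Pd(OAc)2 (5 mol%), SPhos (10 mol%), THF/NMP, 50 °C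
Reagents that add atoms: none
Why: Zinc inserts into the primary C9–I bond (LiCl-assisted) to give alkylzinc iodide 23; zerovalent palladium, formed in situ from Pd(OAc)2 and SPhos, adds oxidatively into the C1–OTf bond of 3, the primary alkyl group is transmetalated from zinc to palladium, and reductive elimination forms the ring C1–C9 bond. The closest known reaction type is the Negishi coupling of primary alkylzinc halides with enol triflates, here applied to a hindered tetrasubstituted partner. No ring is closed and no stereocentre is created: C7 and butenolide C5 enter with fixed configuration and are not touched, and the position of the ring alkene is fixed by the triflate. The step needs chemoselectivity for one C–I and one C–OTf bond in the presence of a butenolide, three silyl ethers and three other alkenes; this is secured by the low basicity and nucleophilicity of alkylzinc halides, by the absence of any other halide or sulfonate, and by silylation of all hydroxyls. The bulky electron-rich biarylphosphine should make reductive elimination at the crowded alkenylpalladium faster than β-hydride elimination of the alkyl group. Because no base is present, the acidic C5–H of the butenolide should not epimerise.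

**Step 15**
Reactants: 24 (5S)-5-[(2Z,5E,7S)-3-({[tert-butyl(dimethyl)silyl]oxy}methyl)-7-methyl-7-[(triethylsilyl)oxy]-9-(2,6,6-trimethylcyclohex-1-en-1-yl)nona-2,5-dien-1-yl]-4-{[(triethylsilyl)oxy]methyl}furan-2(5H)-one
Product: 25 (5S)-4-(hydroxymethyl)-5-[(2Z,5E,7S)-7-hydroxy-3-(hydroxymethyl)-7-methyl-9-(2,6,6-trimethylcyclohex-1-en-1-yl)nona-2,5-dien-1-yl]furan-2(5H)-one
Conditions: HF·pyridine, pyridine, THF, 0 °C to rt
Reagents that add atoms: none
Why: Buffered fluoride desilylation should remove the TBS group and both TES groups without the base that would epimerise C5 and without enough acidity to ionise the tertiary allylic alcohol.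

**Compound list**

1 | 2,2,6-trimethylcyclohexanone (racemic) | CC1CCCC(C)(C)C1=O | starting material
2 | lithium 2,6,6-trimethylcyclohex-1-en-1-olate | CC1=C(O[Li])C(C)(C)CCC1 | intermediate
3 | 2,6,6-trimethylcyclohex-1-en-1-yl trifluoromethanesulfonate | CC1=C(OS(=O)(=O)C(F)(F)F)C(C)(C)CCC1 | intermediate
4 | (2E)-3-methylpent-2-en-4-yn-1-ol | C#C/C(C)=C/CO | starting material
5 | [(2R,3R)-3-ethynyl-3-methyloxiran-2-yl]methanol | OC[C@H]1O[C@]1(C)C#C | intermediate
6 | sodium bis(2-methoxyethoxy)aluminate of (3S)-3-methylpent-4-yne-1,3-diol (cyclic) | C#C[C@]1(C)CCO[Al-](OCCOC)(OCCOC)O1.[Na+] | intermediate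
7 | (3S)-3-methylpent-4-ene-1,3-diol | OCC[C@](C)(O)C=C | intermediate
8 | (3S)-5-iodo-3-methylpent-1-en-3-ol | ICC[C@](C)(O)C=C | intermediate
9 | prop-2-yn-1-ol | C#CCO | starting material
10 | allylmagnesium bromide | C=CC[Mg]Br | starting material
11 | bromomagnesium (2Z)-3-(bromomagnesio)-2-(prop-2-en-1-yl)prop-2-en-1-olate | C=CC/C(=C/[Mg]Br)CO[Mg]Br | intermediate
12 | (2Z)-3-iodo-2-(prop-2-en-1-yl)prop-2-en-1-ol | C=CC/C(=C/I)CO | intermediate
13 | tert-butyl{[(2Z)-3-iodo-2-(prop-2-en-1-yl)prop-2-en-1-yl]oxy}dimethylsilane | C=CC/C(=C/I)CO[Si](C)(C)C(C)(C)C | intermediate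
14 | methyl (2S)-oxirane-2-carboxylate | COC(=O)[C@@H]1CO1 | starting material
15 | alkenylmagnesium chloride from 13 (Mg in place of I, geometry retained) | C=CC/C(=C/[Mg]Cl)CO[Si](C)(C)C(C)(C)C | intermediate
16 | methyl (2S,4Z)-5-({[tert-butyl(dimethyl)silyl]oxy}methyl)-2-hydroxyocta-4,7-dienoate | C=CC/C(=C/C[C@H](O)C(=O)OC)CO[Si](C)(C)C(C)(C)C | intermediate
17 | methyl (2S,4Z)-2-acetoxy-5-({[tert-butyl(dimethyl)silyl]oxy}methyl)octa-4,7-dienoate | C=CC/C(=C/C[C@H](OC(C)=O)C(=O)OC)CO[Si](C)(C)C(C)(C)C | intermediate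
18 | (5S)-5-[(2Z)-3-({[tert-butyl(dimethyl)silyl]oxy}methyl)hexa-2,5-dien-1-yl]-4-hydroxyfuran-2(5H)-one | C=CC/C(=C/C[C@@H]1OC(=O)C=C1O)CO[Si](C)(C)C(C)(C)C | intermediate
19 | (2S)-2-[(2Z)-3-({[tert-butyl(dimethyl)silyl]oxy}methyl)hexa-2,5-dien-1-yl]-5-oxo-2,5-dihydrofuran-3-yl trifluoromethanesulfonate | C=CC/C(=C/C[C@@H]1OC(=O)C=C1OS(=O)(=O)C(F)(F)F)CO[Si](C)(C)C(C)(C)C | intermediate
20 | (5S)-5-[(2Z)-3-({[tert-butyl(dimethyl)silyl]oxy}methyl)hexa-2,5-dien-1-yl]-4-(hydroxymethyl)furan-2(5H)-one | C=CC/C(=C/C[C@@H]1OC(=O)C=C1CO)CO[Si](C)(C)C(C)(C)C | intermediate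
21 | (5S)-5-[(2Z,5E,7S)-3-({[tert-butyl(dimethyl)silyl]oxy}methyl)-7-hydroxy-9-iodo-7-methylnona-2,5-dien-1-yl]-4-(hydroxymethyl)furan-2(5H)-one | ICC[C@](C)(O)/C=C/C/C(=C/C[C@@H]1OC(=O)C=C1CO)CO[Si](C)(C)C(C)(C)C | intermediate
22 | bis(triethylsilyl) ether of 21 (at the C7 hydroxyl and the butenolide CH2OH) | ICC[C@](C)(O[Si](CC)(CC)CC)/C=C/C/C(=C/C[C@@H]1OC(=O)C=C1CO[Si](CC)(CC)CC)CO[Si](C)(C)C(C)(C)C | intermediate
23 | alkylzinc iodide from 22 (ZnI in place of I at C9) | I[Zn]CC[C@](C)(O[Si](CC)(CC)CC)/C=C/C/C(=C/C[C@@H]1OC(=O)C=C1CO[Si](CC)(CC)CC)CO[Si](C)(C)C(C)(C)C | intermediate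
24 | tris-silyl ether of the target (TBS on the chain CH2OH; TES on the C7 hydroxyl and the butenolide CH2OH) | CC1=C(CC[C@](C)(O[Si](CC)(CC)CC)/C=C/C/C(=C/C[C@@H]2OC(=O)C=C2CO[Si](CC)(CC)CC)CO[Si](C)(C)C(C)(C)C)C(C)(C)CCC1 | intermediate
25 | (5S)-4-(hydroxymethyl)-5-[(2Z,5E,7S)-7-hydroxy-3-(hydroxymethyl)-7-methyl-9-(2,6,6-trimethylcyclohex-1-en-1-yl)nona-2,5-dien-1-yl]furan-2(5H)-one | CC1=C(CC[C@](C)(O)/C=C/C/C(=C/C[C@@H]2OC(=O)C=C2CO)CO)C(C)(C)CCC1 | target

**Step count and risks**

Total step count: 15. Longest linear sequence: 11 steps (steps 5 to 15, from prop-2-yn-1-ol).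

Steps most likely to fail:

1. Step 14 (key step). Zinc insertion into the polyfunctional iodide may stay incomplete, and oxidative addition and transmetalation at the doubly flanked tetrasubstituted enol triflate may be slow enough for protodezincation or β-hydride elimination to take over. The fallback makes the ring–chain bond before the butenolide is in the molecule and moves the metathesis to the end; it sets out from 8 and comes back at 25. Iodide 8 is silylated (TESOTf, 2,6-lutidine, CH2Cl2, −78 °C) to (3S)-triethyl[(5-iodo-3-methylpent-1-en-3-yl)oxy]silane F1. Iodine–lithium exchange (t-BuLi, Et2O, −78 °C) and capture with 9-methoxy-9-borabicyclo[3.3.1]nonane give the lithium B-alkyl-B-methoxyborate F2, which is coupled in the same flask with triflate 3 (Pd(dppf)Cl2, aq. K3PO4, DMF, rt; B-alkyl Suzuki–Miyaura coupling) to give triethyl{[(3S)-3-methyl-5-(2,6,6-trimethylcyclohex-1-en-1-yl)pent-1-en-3-yl]oxy}silane F3. Bu4NF in THF frees (3S)-3-methyl-5-(2,6,6-trimethylcyclohex-1-en-1-yl)pent-1-en-3-ol F4. Cross-metathesis of F4 (excess) with 20 under the conditions of step 12 gives the mono-TBS ether of the target F5, and HF·pyridine returns to 25.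

2. Step 3. The second stage of the tandem reduction, hydroalumination of the terminal alkyne, may stall at the aluminium acetylide or run on unselectively, so that mixtures of alkyne and alkene diols result. The fallback separates the two reductions and uses catalytic semihydrogenation for the alkyne; it sets out from 5 and comes back at 7. Red-Al (1.2 equiv, THF, −20 °C) opens only the epoxide and (3S)-3-methylpent-4-yne-1,3-diol F6 is isolated; hydrogenation over Pd/CaCO3 poisoned with Pb(OAc)2 (Lindlar catalyst) with quinoline in EtOAc then gives 7.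

3. Step 9. The amide base may remove the C2–H of the α-acetoxy ester instead of an acetyl proton, or the product may exchange protons before it is trapped as the tetronate; either would erode the configuration of the future butenolide C5. The fallback builds the ring under neutral conditions by an intramolecular Wittig reaction; it sets out from 16 and comes back at 18. Transesterification of 16 in allyl alcohol with catalytic Ti(OiPr)4 (80 °C) gives allyl (2S,4Z)-5-({[tert-butyl(dimethyl)silyl]oxy}methyl)-2-hydroxyocta-4,7-dienoate F7. Ketenylidenetriphenylphosphorane (Ph3P=C=C=O, toluene, 80 °C) acylates the hydroxyl and the resulting ester ylide olefinates the allyl ester carbonyl to give (5S)-4-(allyloxy)-5-[(2Z)-3-({[tert-butyl(dimethyl)silyl]oxy}methyl)hexa-2,5-dien-1-yl]furan-2(5H)-one F8. Deallylation with Pd(PPh3)4 (cat.) and morpholine in THF at rt gives 18.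

**Further compounds**

F1 | step 14 | (3S)-triethyl[(5-iodo-3-methylpent-1-en-3-yl)oxy]silane | ICC[C@](C)(O[Si](CC)(CC)CC)C=C
F2 | step 14 | lithium B-alkyl-B-methoxy-9-borabicyclo[3.3.1]nonane borate from F1 | [Li+].CO[B-]1(CC[C@](C)(O[Si](CC)(CC)CC)C=C)C2CCCC1CCC2
F3 | step 14 | triethyl{[(3S)-3-methyl-5-(2,6,6-trimethylcyclohex-1-en-1-yl)pent-1-en-3-yl]oxy}silane | CC1=C(CC[C@](C)(O[Si](CC)(CC)CC)C=C)C(C)(C)CCC1
F4 | step 14 | (3S)-3-methyl-5-(2,6,6-trimethylcyclohex-1-en-1-yl)pent-1-en-3-ol | CC1=C(CC[C@](C)(O)C=C)C(C)(C)CCC1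
F5 | step 14 | mono-TBS ether of the target (TBS on the chain CH2OH) | CC1=C(CC[C@](C)(O)/C=C/C/C(=C/C[C@@H]2OC(=O)C=C2CO)CO[Si](C)(C)C(C)(C)C)C(C)(C)CCC1
F6 | step 3 | (3S)-3-methylpent-4-yne-1,3-diol | OCC[C@](C)(O)C#C
F7 | step 9 | allyl (2S,4Z)-5-({[tert-butyl(dimethyl)silyl]oxy}methyl)-2-hydroxyocta-4,7-dienoate | C=CC/C(=C/C[C@H](O)C(=O)OCC=C)CO[Si](C)(C)C(C)(C)C
F8 | step 9 | (5S)-4-(allyloxy)-5-[(2Z)-3-({[tert-butyl(dimethyl)silyl]oxy}methyl)hexa-2,5-dien-1-yl]furan-2(5H)-one | C=CC/C(=C/C[C@@H]1OC(=O)C=C1OCC=C)CO[Si](C)(C)C(C)(C)C
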